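## Retrosynthetic overview
1. Numbering follows the target SMILES: C1 CH(OAc), C2, C3 C(CH3)(OAc), C4, C5 (fusion CH), C6, C7 (C=O), C8=C9, C10, C11, N12, C13, C14, C15, C16 (quaternary). Ring A = C1–C5 + C16, ring B = C5–C8 + C16, ring C = C8 to C16 through N12.
2. Feature used: C8–C16 is the single bond common to ring B and ring C, and it ends at the quaternary C16. Removing it merges both rings into one twelve-membered ring (C5 to C16) on ring A, with C8≡C9 as alkyne and C1=C16 as enol silane (22). One transannular C–C bond formation then gives rings B and C, C16 and the C8=C9 alkene.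
3. After the key step only functional-group work remains: 29 ⇐ 27 (Boc removal) ⇐ 26 (two acetates) ⇐ 25 (allylic oxidation at C7) ⇐ 24 (desilylation) ⇐ 23 (C1 reduction).
4. 22 ⇐ C7–C8 by Nozaki–Hiyama–Kishi closure of iodoalkyne aldehyde 20 ⇐ C5–C6 by Mukaiyama–Michael addition of 18 to enone 17 ⇐ C15–C16 by B-alkyl Suzuki coupling of iodoenone 14 with arm 7 (from 1 and 3).
5. Ring order: ring A comes with 8 and is made chiral at C3 (epoxidation, reductive opening); then the twelve-membered ring; then rings B and C together.

Key step: step 15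

Assumption 1 (step 4): the quinine-derived primary amine salt is taken to give the (2S,3S)-epoxide; if its sense of induction is the opposite, the quinidine-derived pseudoenantiomer is used and nothing else changes.
Assumption 2 (C7): step 13 is expected to give both C7 epimers, which are carried on together because C7 becomes a carbonyl carbon in step 18; names and SMILES of 21–25 show the (7S) epimer only.

## Route

Step 1
Reactants: 1 but-3-yn-1-amine
Product: 2 tert-butyl but-3-yn-1-ylcarbamate
Conditions: Boc2O, CH2Cl2, 0 °C to rt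
Reagents that add atoms: di-tert-butyl dicarbonate, CC(C)(C)OC(=O)OC(=O)OC(C)(C)C
Why: Carbamate formation by N-acylation of the primary amine with the dicarbonate masks N12 with a group that tolerates the bases, boranes, hydrides and low-valent metals ahead and is removed last.

Step 2
Reactants: 2 tert-butyl but-3-yn-1-ylcarbamate; 3 allyl bromide
Product: 5 tert-butyl allyl(but-3-yn-1-yl)carbamate, via sodium carbamate 4 (not isolated)
Conditions: NaH, DMF, 0 °C; then 3, 0 °C to rt
Reagents that add atoms: none
Why: SN2 N-alkylation of a carbamate anion: the N–H is more acidic than the alkyne C–H, so one equivalent of NaH deprotonates nitrogen only and the allylic bromide then delivers C13–C15 as an allyl group.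

Step 3
Reactants: 5 tert-butyl allyl(but-3-yn-1-yl)carbamate
Product: 7 tert-butyl allyl[4-(trimethylsilyl)but-3-yn-1-yl]carbamate, via lithium acetylide 6 (not isolated)
Conditions: n-BuLi, THF, −78 °C; then Me3SiCl, −78 to 0 °C
Reagents that add atoms: chlorotrimethylsilane, C[Si](C)(C)Cl
Why: Deprotonation and C-silylation of the terminal alkyne, fast at −78 °C where the Boc group is not attacked, caps C8 so that the alkyne stays out of the hydroboration and of the palladium chemistry of step 9.

Step 4
Reactants: 8 3-methylcyclohex-2-en-1-one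
Product: 9 (2S,3S)-2,3-epoxy-3-methylcyclohexan-1-one
Conditions: 9-amino-9-deoxy-epi-quinine (10 mol %), CF3CO2H (20 mol %), aq. H2O2, dioxane, 30–50 °C
Reagents that add atoms: hydrogen peroxide, OO
Why: Amine-catalysed asymmetric nucleophilic epoxidation (iminium–enamine variant of the Weitz–Scheffer reaction): the chiral primary amine salt converts 8 into an iminium ion, H2O2 adds to C3 on the face left open by the catalyst and the peroxy-enamine closes the oxirane, which sets the C3–O stereocentre (and a C2 centre that is removed in step 5).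

Step 5
Reactants: 9 (2S,3S)-2,3-epoxy-3-methylcyclohexan-1-one
Product: 10 (S)-3-hydroxy-3-methylcyclohexan-1-one
Conditions: SmI2 (2.2 equiv), THF/MeOH, −90 °C
Reagents that add atoms: none
Why: Single-electron reductive opening of an α,β-epoxy ketone: two electrons from SmI2 break only the C2–O bond next to the carbonyl group and methanol protonates the samarium enolate, so the C3–O bond and its configuration are untouched and the cold, nearly neutral medium avoids dehydration of the aldol.

Step 6
Reactants: 10 (S)-3-hydroxy-3-methylcyclohexan-1-one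
Product: 11 (S)-3-methyl-3-(triethylsilyloxy)cyclohexan-1-one
Conditions: Et3SiOTf, 2,6-lutidine, CH2Cl2, −78 °C
Reagents that add atoms: triethylsilyl trifluoromethanesulfonate, CC[Si](CC)(CC)OS(=O)(=O)C(F)(F)F
Why: Silylation of a hindered tertiary alcohol with a silyl triflate and a non-nucleophilic pyridine base, run cold so that O-silylation is faster than enol silane formation or β-elimination.

Step 7
Reactants: 11 (S)-3-methyl-3-(triethylsilyloxy)cyclohexan-1-one
Product: 13 (S)-5-methyl-5-(triethylsilyloxy)cyclohex-2-en-1-one, via lithium enolate 12 (not isolated)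
Conditions: LiN(iPr)2, THF, −78 °C; then PhS(Cl)=NtBu, −78 °C
Reagents that add atoms: none
Why: Mukaiyama dehydrogenation: kinetic deprotonation takes place at C16, the α-CH2 remote from the quaternary C3, the enolate attacks sulfur of the sulfinimidoyl chloride and intramolecular syn elimination at −78 °C gives the C5=C16 enone under conditions too mild for loss of the β-silyloxy group.

Step 8
Reactants: 13 (S)-5-methyl-5-(triethylsilyloxy)cyclohex-2-en-1-one
Product: 14 (S)-2-iodo-5-methyl-5-(triethylsilyloxy)cyclohex-2-en-1-one
Conditions: I2, pyridine/CH2Cl2, 0 °C to rt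
Reagents that add atoms: iodine, II
Why: α-Iodination of an enone by the addition–iodination–elimination sequence (Baylis–Hillman-type activation): pyridine adds reversibly to C5, the resulting enolate is iodinated at C16 and loss of pyridine restores the enone.

Step 9
Reactants: 7 tert-butyl allyl[4-(trimethylsilyl)but-3-yn-1-yl]carbamate; 14 (S)-2-iodo-5-methyl-5-(triethylsilyloxy)cyclohex-2-en-1-one
Product: 16 tert-butyl (S)-{3-[4-methyl-6-oxo-4-(triethylsilyloxy)cyclohex-1-en-1-yl]propyl}[4-(trimethylsilyl)but-3-yn-1-yl]carbamate, via B-alkyl-9-BBN borane 15 (not isolated)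
Conditions: 7, 9-BBN, THF, 0 °C to rt; then 14, PdCl2(dppf) (5 mol %), AsPh3, aq. K3PO4, DMF, rt
Reagents that add atoms: none
Why: Hydroboration followed by B-alkyl Suzuki–Miyaura coupling: 9-BBN adds anti-Markovnikov to the monosubstituted alkene far faster than to the silyl-capped alkyne, and the primary alkylborane couples with the α-iodoenone at room temperature to form C15–C16, the phosphate base being mild enough for the β-silyloxy ketone and the C–Si bond.

Step 10
Reactants: 16 silyl-capped alkynyl enone
Product: 17 tert-butyl (S)-(4-iodobut-3-yn-1-yl){3-[4-methyl-6-oxo-4-(triethylsilyloxy)cyclohex-1-en-1-yl]propyl}carbamate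
Conditions: NIS, AgNO3 (20 mol %), DMF, rt, dark
Reagents that add atoms: N-iodosuccinimide, O=C1CCC(=O)N1I
Why: Silver-catalysed iododesilylation of an alkynylsilane (ipso substitution by way of the silver acetylide) turns the cap on C8 directly into the C–I bond needed in step 13, and it is placed before step 11 so that NIS never meets an enol silane.

Step 11
Reactants: 17 iodoalkynyl enone; 18 tert-butyl[(1-methoxyethenyl)oxy]dimethylsilane
Product: 19 methyl 2-[(1S,5S)-2-{3-[(tert-butoxycarbonyl)(4-iodobut-3-yn-1-yl)amino]propyl}-3-(tert-butyldimethylsilyloxy)-5-methyl-5-(triethylsilyloxy)cyclohex-2-en-1-yl]acetate (3S,5S in route numbering; C6 cis to the C3 oxygen)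
Conditions: TBSOTf (20 mol %), 2,6-di-tert-butyl-4-methylpyridine (10 mol %), CH2Cl2, −78 °C
Reagents that add atoms: none
Why: Mukaiyama–Michael addition with silyl transfer: catalytic TBSOTf silylates the enone oxygen, the ketene silyl acetal attacks C5 and passes its silyl group on, which gives the regiodefined C1=C16 TBS enol ether and C6–C7 at the ester level without harm to the C8–I bond; C5 is set by C3, because the silylated enone should react through the half-chair with the C3 methyl group pseudo-equatorial and the smaller, cation-stabilising C3–O bond pseudo-axial, and the stereoelectronically preferred axial attack on that conformer places C6 cis to the C3 oxygen.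

Step 12
Reactants: 19 methyl ester enol silane
Product: 20 aldehyde (3S,5S): as 19 but with C7 as CHO
Conditions: iBu2AlH (1.1 equiv), CH2Cl2, −78 °C; then MeOH, aq. potassium sodium tartrate
Reagents that add atoms: none
Why: Partial reduction of an ester to the aldehyde: the tetrahedral aluminium hemiacetal persists at −78 °C and collapses only on work-up, and carbamate, iodoalkyne, enol silane and silyl ether are inert to one equivalent of iBu2AlH at this temperature.

Step 13
Reactants: 20 iodoalkyne aldehyde
Product: 21 twelve-membered propargylic alcohol (3S,5R,7S): ring A with C1(OTBS)=C16 and C3(CH3)(OTES), fused at C5/C16 to the ring C5–C6–C7(OH)–C8≡C9–C10–C11–N12(Boc)–C13–C14–C15–C16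
Conditions: CrCl2 (8 equiv), NiCl2 (1 mol % of the CrCl2), THF, rt, slow addition of 20 (final 0.002 M)
Reagents that add atoms: none
Why: Nozaki–Hiyama–Kishi reaction: zerovalent nickel inserts into the C8–I bond and transmetalation gives an alkynyl species of trivalent chromium that is nucleophilic but hardly basic, so it adds to the enolisable C7 aldehyde without touching carbamate or enol silane, slow addition at high dilution favours closure of the nearly strain-free twelve-membered cycloalkyne over oligomers, and the new stereocentre C7 is left uncontrolled because it is erased in step 18.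

Step 14
Reactants: 21 twelve-membered propargylic alcohol
Product: 22 twelve-membered alkynyl silyl enol ether (3S,5R,7S): as 21 but with C7–OTBS
Conditions: TBSCl, imidazole, DMF, rt
Reagents that add atoms: tert-butyldimethylsilyl chloride, CC(C)(C)[Si](C)(C)Cl
Why: Imidazole-catalysed silyl ether formation on the secondary propargylic alcohol keeps C7 at the alcohol level, so that the alkyne is not polarised towards C9 as in an ynone, and removes an O–H that could rearrange or add under gold catalysis.

Step 15
Reactants: 22 twelve-membered alkynyl silyl enol ether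
Product: 23 tricyclic C1 ketone (3S,5R,7S,16S; C8=C9 E): rings A, B and C in place, cis A/B fusion, C7–OTBS, C3–OTES, N12–Boc
Conditions: Ph3PAuCl (10 mol %), AgBF4 (10 mol %), CH2Cl2/MeOH (10:1), 0.01 M, rt to 40 °C
Reagents that add atoms: none
Why: Proposed new method: Ph3PAu+ (from Ph3PAuCl and AgBF4) binds the outer face of the ring alkyne C8≡C9, the enol carbon C16 adds to C8 from inside the ring and therefore anti to gold, methanol removes the silyl group from the silyloxocarbenium ion at C1 and the proton so released cleaves the C9–Au bond with retention. The closest known reaction type is the 5-exo-dig carbocyclisation of silyl enol ethers onto tethered alkynes under cationic monovalent gold (Conia-ene type), which is established for open tethers but has not been run across a ring. Ring B (C5, C6, C7, C8, C16) closes in the 5-exo-dig mode through the C5–C6–C7 tether, and ring C (C8 to C16 by way of N12) is not closed by a second event but is the nine-atom remainder of the twelve-membered ring once C8–C16 divides it. The only new stereocentre, C16, is controlled by C5: allylic strain with C15 keeps C6 pseudo-axial, the three-atom tether holds C8 under the face of the C1=C16 bond that carries C6, so the A/B fusion can only be cis and C15 is pushed to the opposite face, while anti addition fixes C10 syn to C16 on the C8=C9 bond, the only geometry a nine-membered ring can hold. The step needs attack at C8 rather than C9 (6-endo-dig), which the shorter reach to C8, the slippage of the bulky Ph3PAu unit towards C9 and away from the C7 silyl ether, and the more strained eight-membered remainder of the endo path should secure. It also needs C16 to outrun the Boc carbonyl oxygen (6-exo attack at C9) and methanolysis of the enol ether, for which the far higher π-nucleophilicity of the tetrasubstituted enol silane, its enforced proximity to the alkyne and the robust TBS group are relied on.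

Step 16
Reactants: 23 tricyclic C1 ketone
Product: 24 tricyclic C1 alcohol (1S,3S,5R,7S,16S): C1–OH equatorial, cis to the C3 oxygen and to C8
Conditions: SmI2 (excess), H2O, THF, 0 °C to rt
Reagents that add atoms: none
Why: Ketyl-type single-electron reduction (SmI2–H2O) under product-development control: in the ring A chair that keeps C8 axial and C15 equatorial an axial C1–O bond would be syn-diaxial to the axial C3 methyl group, so protonation at C1 should give the equatorial alcohol with C1–O cis to C3–O and to C8 as the target requires, whereas a hydride reagent would have to choose between a face blocked by that methyl group and one blocked by rings B and C.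

Step 17
Reactants: 24 tricyclic C1 alcohol
Product: 25 N-Boc triol (1S,3S,5R,7S,16S): free OH at C1, C3 and C7
Conditions: HF·pyridine, pyridine, THF, 0 °C to rt
Reagents that add atoms: none
Why: Fluoride-driven desilylation (formation of strong Si–F bonds) frees the C7 and C3 hydroxyl groups, the pyridine buffer keeping the medium too weakly acidic to touch the Boc group or to ionise the allylic alcohol.

Step 18
Reactants: 25 N-Boc triol
Product: 26 N-Boc enone diol (1S,3S,5S,16S; C8=C9 E): C7 ketone conjugated with C8=C9
Conditions: MnO2 (activated, excess), CH2Cl2, rt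
Reagents that add atoms: none
Why: Chemoselective allylic oxidation on the MnO2 surface: only the C7 hydroxyl group is allylic, so both C7 epimers converge on the C7 enone while the saturated secondary C1 and tertiary C3 alcohols are left alone.

Step 19
Reactants: 26 N-Boc enone diol
Product: 27 N-Boc diacetate (1S,3S,5S,16S; C8=C9 E)
Conditions: Ac2O, Et3N, DMAP, CH2Cl2, rt to 40 °C
Reagents that add atoms: acetic anhydride, CC(=O)OC(C)=O
Why: DMAP-catalysed acylation (Steglich-type nucleophilic catalysis): the N-acetylpyridinium ion is reactive enough for the neopentyl-type secondary C1 alcohol and the tertiary C3 alcohol, N12 is still blocked as its carbamate, and no C–O bond at a stereocentre is broken.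

Step 20
Reactants: 27 N-Boc diacetate
Product: 29 target CNP0120442.1 (1S,3S,5S,16S; C8=C9 E), via trimethylsilyl carbamate 28 (not isolated)
Conditions: Me3SiOTf, 2,6-lutidine, CH2Cl2, 0 °C; then MeOH; aq. NaHCO3
Reagents that add atoms: none
Why: Silyl triflate-mediated Boc cleavage: the carbamate carbonyl oxygen, the most Lewis-basic site, is silylated, the tert-butyl group leaves as isobutene to the lutidine buffer and methanolysis with loss of CO2 frees N12–H, so that no strong protic acid ever meets the ionisable tertiary C3 acetate and any silyl dienol ether formed at C7 reverts on the same quench.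

## Compound list
1 | but-3-yn-1-amine | C#CCCN | starting material
2 | tert-butyl but-3-yn-1-ylcarbamate | C#CCCNC(=O)OC(C)(C)C | intermediate
3 | allyl bromide | C=CCBr | starting material
4 | sodium carbamate of 2 | C#CCC[N-]C(=O)OC(C)(C)C.[Na+] | intermediate
5 | tert-butyl allyl(but-3-yn-1-yl)carbamate | C#CCCN(CC=C)C(=O)OC(C)(C)C | intermediate
6 | lithium acetylide of 5 | [Li]C#CCCN(CC=C)C(=O)OC(C)(C)C | intermediate
7 | tert-butyl allyl[4-(trimethylsilyl)but-3-yn-1-yl]carbamate | C[Si](C)(C)C#CCCN(CC=C)C(=O)OC(C)(C)C | intermediate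
8 | 3-methylcyclohex-2-en-1-one | CC1=CC(=O)CCC1 | starting material
9 | (2S,3S)-2,3-epoxy-3-methylcyclohexan-1-one | O=C1CCC[C@]2(C)O[C@H]12 | intermediate
10 | (S)-3-hydroxy-3-methylcyclohexan-1-one | O=C1CCC[C@](C)(O)C1 | intermediate
11 | (S)-3-methyl-3-(triethylsilyloxy)cyclohexan-1-one | O=C1CCC[C@](C)(O[Si](CC)(CC)CC)C1 | intermediate
12 | lithium enolate of 11 (C1=C16) | [Li]OC1=CCC[C@](C)(O[Si](CC)(CC)CC)C1 | intermediate
13 | (S)-5-methyl-5-(triethylsilyloxy)cyclohex-2-en-1-one | O=C1C=CC[C@](C)(O[Si](CC)(CC)CC)C1 | intermediate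
14 | (S)-2-iodo-5-methyl-5-(triethylsilyloxy)cyclohex-2-en-1-one | O=C1C(I)=CC[C@](C)(O[Si](CC)(CC)CC)C1 | intermediate
15 | B-alkyl-9-BBN borane from 7 | C[Si](C)(C)C#CCCN(CCCB1C2CCCC1CCC2)C(=O)OC(C)(C)C | intermediate
16 | silyl-capped alkynyl enone (S) | O=C1C(CCCN(CCC#C[Si](C)(C)C)C(=O)OC(C)(C)C)=CC[C@](C)(O[Si](CC)(CC)CC)C1 | intermediate
17 | iodoalkynyl enone (S) | O=C1C(CCCN(CCC#CI)C(=O)OC(C)(C)C)=CC[C@](C)(O[Si](CC)(CC)CC)C1 | intermediate
18 | tert-butyl[(1-methoxyethenyl)oxy]dimethylsilane | C=C(OC)O[Si](C)(C)C(C)(C)C | starting material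
19 | methyl ester enol silane (3S,5S) | COC(=O)C[C@@H]1C[C@](C)(O[Si](CC)(CC)CC)CC(O[Si](C)(C)C(C)(C)C)=C1CCCN(CCC#CI)C(=O)OC(C)(C)C | intermediate
20 | iodoalkyne aldehyde (3S,5S) | O=CC[C@@H]1C[C@](C)(O[Si](CC)(CC)CC)CC(O[Si](C)(C)C(C)(C)C)=C1CCCN(CCC#CI)C(=O)OC(C)(C)C | intermediate
21 | twelve-membered propargylic alcohol (3S,5R,7S) | CC(C)(C)[Si](C)(C)OC1=C2CCCN(C(=O)OC(C)(C)C)CCC#C[C@@H](O)C[C@@H]2C[C@](C)(O[Si](CC)(CC)CC)C1 | intermediate
22 | twelve-membered alkynyl silyl enol ether (3S,5R,7S), key-step precursor | CC(C)(C)[Si](C)(C)OC1=C2CCCN(C(=O)OC(C)(C)C)CCC#C[C@@H](O[Si](C)(C)C(C)(C)C)C[C@@H]2C[C@](C)(O[Si](CC)(CC)CC)C1 | intermediate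
23 | tricyclic C1 ketone (3S,5R,7S,16S), key-step product | O=C1C[C@@](C)(O[Si](CC)(CC)CC)C[C@H]2C[C@H](O[Si](C)(C)C(C)(C)C)/C3=C/CCN(C(=O)OC(C)(C)C)CCC[C@@]321 | intermediate
24 | tricyclic C1 alcohol (1S,3S,5R,7S,16S) | O[C@H]1C[C@@](C)(O[Si](CC)(CC)CC)C[C@H]2C[C@H](O[Si](C)(C)C(C)(C)C)/C3=C/CCN(C(=O)OC(C)(C)C)CCC[C@@]321 | intermediate
25 | N-Boc triol (1S,3S,5R,7S,16S) | O[C@H]1C[C@@](C)(O)C[C@H]2C[C@H](O)/C3=C/CCN(C(=O)OC(C)(C)C)CCC[C@@]321 | intermediate
26 | N-Boc enone diol (1S,3S,5S,16S) | O[C@H]1C[C@@](C)(O)C[C@H]2CC(=O)/C3=C/CCN(C(=O)OC(C)(C)C)CCC[C@@]321 | intermediate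
27 | N-Boc diacetate (1S,3S,5S,16S) | CC(=O)O[C@H]1C[C@@](C)(OC(C)=O)C[C@H]2CC(=O)/C3=C/CCN(C(=O)OC(C)(C)C)CCC[C@@]321 | intermediate
28 | trimethylsilyl carbamate of the target | CC(=O)O[C@H]1C[C@@](C)(OC(C)=O)C[C@H]2CC(=O)/C3=C/CCN(C(=O)O[Si](C)(C)C)CCC[C@@]321 | intermediate
29 | CNP0120442.1 (1S,3S,5S,16S; C8=C9 E) | CC(=O)O[C@H]1C[C@@](C)(OC(C)=O)C[C@H]2CC(=O)/C3=C/CCNCCC[C@@]321 | target

## Step count and risks
Total steps: 20. Longest linear sequence: 17 steps (steps 4–20, from 8); the arm 7 takes 3 steps and joins at step 9.

**1. Step 15 (key step).**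
- Three processes may defeat it: attack at C9 instead of C8 (6-endo closure), capture of the activated alkyne by the Boc carbonyl oxygen, or methanolysis of the enol silane before the C–C bond forms.
- The fallback uses known chemistry and closes the two rings one after the other. It sets out from 14 and 2 and comes back at 23.
- Stille coupling of 14 with allyltributylstannane (Pd2(dba)3, AsPh3, THF) should give (S)-2-allyl-5-methyl-5-(triethylsilyloxy)cyclohex-2-en-1-one F1.
- Addition of 18 under the conditions of step 11 gives the C16-allyl ester enol silane F2, and iBu2AlH at −78 °C gives the C16-allyl aldehyde enol silane F3.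
- Carbamate 2 is deprotonated twice with n-BuLi to the N,C-dilithio carbamate F4. This adds to F3 to give the open-chain propargylic alcohol F5, protected (TBSCl, imidazole) as the open-chain propargylic silyl ether F6.
- Ph3PAuCl/AgBF4 in CH2Cl2/MeOH then closes ring B alone. This is the established open-tether 5-exo-dig cyclisation of an enol silane, and it gives the cis-hydrindanone F7 with C16 quaternary and C10 syn to C16.
- Hydroboration of the allyl group with 9-BBN gives the B-alkyl-9-BBN adduct F8, oxidised with NaBO3·4H2O to the C13 primary alcohol F9. I2, PPh3 and imidazole give the C13 primary iodide F10.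
- KOtBu in dilute THF closes ring C by intramolecular N-alkylation of the carbamate anion (N12–C13), a known way to nine-membered azacycles, to give 23. The equatorial C3–O bond is poorly aligned for β-elimination from the C1 enolate.

**2. Step 13.**
- Oligomerisation may outrun ring closure, and the alkynylchromium species may be protonated before it reaches the aldehyde.
- The fallback forms C7–C8 between two molecules and closes the ring at the triple bond by ring-closing alkyne metathesis. It sets out from 5 (by way of its acetylide 6) and 14 and comes back at 22, and step 10 is no longer needed.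
- Acetylide 6 is quenched with MeI to give tert-butyl allyl(pent-3-yn-1-yl)carbamate F11.
- 9-BBN gives the pentynyl B-alkyl-9-BBN borane F12, coupled with 14 as in step 9 to the pentynyl enone F13.
- Addition of 18 as in step 11 gives the pentynyl ester enol silane F14, and iBu2AlH gives the pentynyl aldehyde enol silane F15.
- CH3C≡CMgBr adds to F15 (THF, −78 °C) to give the diyne alcohol F16, silylated (TBSCl, imidazole) to the diyne silyl ether F17.
- Mo(≡CC6H4OMe-4)(OSiPh3)3 with 5 Å molecular sieves in dilute toluene then closes the twelve-membered cycloalkyne with loss of but-2-yne and gives 22.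

**3. Step 16.**
- Electron transfer to the hindered carbonyl group may be sluggish, and protonation at C1 may show poor facial selectivity.
- The fallback separates reduction from stereocontrol. It sets out from 23 and comes back at 24.
- NaBH4 in MeOH at 0 °C reduces 23 under kinetic control.
- Whatever part is the axial C1 alcohol F18 is equilibrated with Al(OiPr)3 and a trace of acetone in hot toluene/iPrOH (Meerwein–Ponndorf–Verley/Oppenauer redox equilibrium). This drains it into the thermodynamically preferred equatorial alcohol 24.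

## Further compounds
F1 | step 15 | (S)-2-allyl-5-methyl-5-(triethylsilyloxy)cyclohex-2-en-1-one | O=C1C(CC=C)=CC[C@](C)(O[Si](CC)(CC)CC)C1
F2 | step 15 | C16-allyl ester enol silane | COC(=O)C[C@@H]1C[C@](C)(O[Si](CC)(CC)CC)CC(O[Si](C)(C)C(C)(C)C)=C1CC=C
F3 | step 15 | C16-allyl aldehyde enol silane | O=CC[C@@H]1C[C@](C)(O[Si](CC)(CC)CC)CC(O[Si](C)(C)C(C)(C)C)=C1CC=C
F4 | step 15 | N,C-dilithio carbamate | [Li]C#CCCN([Li])C(=O)OC(C)(C)C
F5 | step 15 | open-chain propargylic alcohol | CC(C)(C)OC(=O)NCCC#C[C@@H](O)C[C@@H]1C[C@](C)(O[Si](CC)(CC)CC)CC(O[Si](C)(C)C(C)(C)C)=C1CC=C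
F6 | step 15 | open-chain propargylic silyl ether | CC(C)(C)OC(=O)NCCC#C[C@@H](O[Si](C)(C)C(C)(C)C)C[C@@H]1C[C@](C)(O[Si](CC)(CC)CC)CC(O[Si](C)(C)C(C)(C)C)=C1CC=C
F7 | step 15 | cis-hydrindanone | O=C1C[C@@](C)(O[Si](CC)(CC)CC)C[C@H]2C[C@H](O[Si](C)(C)C(C)(C)C)/C(=C/CCNC(=O)OC(C)(C)C)[C@]21CC=C
F8 | step 15 | B-alkyl-9-BBN adduct | O=C1C[C@@](C)(O[Si](CC)(CC)CC)C[C@H]2C[C@H](O[Si](C)(C)C(C)(C)C)/C(=C/CCNC(=O)OC(C)(C)C)[C@]21CCCB3C4CCCC3CCC4
F9 | step 15 | C13 primary alcohol | O=C1C[C@@](C)(O[Si](CC)(CC)CC)C[C@H]2C[C@H](O[Si](C)(C)C(C)(C)C)/C(=C/CCNC(=O)OC(C)(C)C)[C@]21CCCO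
F10 | step 15 | C13 primary iodide | O=C1C[C@@](C)(O[Si](CC)(CC)CC)C[C@H]2C[C@H](O[Si](C)(C)C(C)(C)C)/C(=C/CCNC(=O)OC(C)(C)C)[C@]21CCCI
F11 | step 13 | tert-butyl allyl(pent-3-yn-1-yl)carbamate | CC#CCCN(CC=C)C(=O)OC(C)(C)C
F12 | step 13 | pentynyl B-alkyl-9-BBN borane | CC#CCCN(CCCB1C2CCCC1CCC2)C(=O)OC(C)(C)C
F13 | step 13 | pentynyl enone | O=C1C(CCCN(CCC#CC)C(=O)OC(C)(C)C)=CC[C@](C)(O[Si](CC)(CC)CC)C1
F14 | step 13 | pentynyl ester enol silane | COC(=O)C[C@@H]1C[C@](C)(O[Si](CC)(CC)CC)CC(O[Si](C)(C)C(C)(C)C)=C1CCCN(CCC#CC)C(=O)OC(C)(C)C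
F15 | step 13 | pentynyl aldehyde enol silane | O=CC[C@@H]1C[C@](C)(O[Si](CC)(CC)CC)CC(O[Si](C)(C)C(C)(C)C)=C1CCCN(CCC#CC)C(=O)OC(C)(C)C
F16 | step 13 | diyne alcohol | CC#C[C@@H](O)C[C@@H]1C[C@](C)(O[Si](CC)(CC)CC)CC(O[Si](C)(C)C(C)(C)C)=C1CCCN(CCC#CC)C(=O)OC(C)(C)C
F17 | step 13 | diyne silyl ether | CC#C[C@@H](O[Si](C)(C)C(C)(C)C)C[C@@H]1C[C@](C)(O[Si](CC)(CC)CC)CC(O[Si](C)(C)C(C)(C)C)=C1CCCN(CCC#CC)C(=O)OC(C)(C)C
F18 | step 16 | axial C1 alcohol | O[C@@H]1C[C@@](C)(O[Si](CC)(CC)CC)C[C@H]2C[C@H](O[Si](C)(C)C(C)(C)C)/C3=C/CCN(C(=O)OC(C)(C)C)CCC[C@@]321
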